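(All runs come from a simulation with made-up constants.)

Under the overall equation, target plus starting material left equals the starting-material charge, and target plus partner left equals the partner charge. Teal at 13 min should therefore hold 0.143 M of starting material and 0.0927 M of partner, yet its last interval adds 0.001900 M of target, less than the 0.0229 M of its first 0.58 min. Something beside that equation is at work.

| flask | starting material | partner | time |
|---|---|---|---|
| teal | 0.250 M | 0.200 M |  |
| ochre | 0.100 M | 0.0500 M |  |
| green | 0.750 M | 0.200 M |  |
| blue | 0.500 M | 0.100 M | 13 min |

| run | time / min | [target] / M |
|---|---|---|
| teal run | 0.58 | 0.0229 |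
| teal run | 1.8 | 0.0536 |
| teal run | 3.4 | 0.0753 |
| teal run | 5.3 | 0.0900 |
| teal run | 7.6 | 0.0989 |
| teal run | 10 | 0.1054 |
| teal run | 13 | 0.1073 |
| ochre run | 0.58 | 0 |
| ochre run | 1.8 | 0.0019 |
| ochre run | 3.4 | 0.0024 |
| ochre run | 5.3 | 0.0023 |
| ochre run | 7.6 | 0.0032 |
| ochre run | 10 | 0.0061 |
| ochre run | 13 | 0.0029 |
| green run | 0.58 | 0.0623 |
| green run | 1.8 | 0.1294 |
| green run | 3.4 | 0.1569 |
| green run | 5.3 | 0.1672 |
| green run | 7.6 | 0.1680 |
| green run | 10 | 0.1678 |
| green run | 13 | 0.1661 |

(each reading ± 0.001 M)

- Overall: starting material + partner -> target.
- Constant volume, constant temperature.
- "The second partner" is partner.
- An order is taken over about fifteen percent of the charge, up and down.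

* how the opening rate goes with [starting material] round the charge of the teal run: the exponent of the rate at two percent of starting material gone to target (one fixed amount of target, the same in the runs compared)
* how the opening rate goes with [partner] round the charge of the teal run: the exponent of the rate at two percent of starting material gone to target
* target in the blue run at 13 min, as a share of the starting material charged

My own reckoning starts from the readings. Green over teal at 0.58 min gives an order of 0.911 in starting material. Teal over ochre at 1.8 min then gives 1.81 in partner, a loose value: ochre's reading is 0.0019 M, with a scatter of 0.001 M. Take first order and second order. Each partner is then captured at a rate that goes as Π, the starting-material charge times the partner charge. Suppose partner also leaks away by a first-order path with one constant at this temperature. Control then passes from capture to leak at a crossing, and with starting material held, the partner share φ at a given time depends on Π.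

Teal gives 0.536 for φ, target at 13 min over partner charged, at Π of 0.0500 M^2. Blue has Π of 0.0500 M^2, equal to teal's, so blue first reckons at 10.7% of its starting material.

The weak link is the held starting material: by the reading at 13 min, teal has turned 42.9% of its charge to target, and blue, on this first reckoning, 10.7%. With mean starting material in Π, teal stands at 0.0393 M^2, blue at 0.0473 M^2 and green, with φ of 0.830, at 0.133 M^2. Interpolating on the logarithm gives blue a φ of 0.581, hence 11.6%.

The forecast gives orders of 1 and 2 and 10% for blue, within 6% to 15%, on the ground of “a decaying catalyst or activator”. My figure stands above its central value and below its high end.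

The orders come out at 1.1 and 2.1, and blue at 13 min gives 12.0%.

    starting material + 2 partner → target + partner (4.422 L² mol⁻² min⁻¹)
    partner → lost reagent (0.1314 min⁻¹)
    starting material + partner + target → 2 target (7.080 L² mol⁻² min⁻¹)

The path from partner to lost reagent moves the readings by 28 scatter units, root mean square. Blue's φ comes to 0.602, above teal's 0.536 and below green's 0.830. In blue at 13 min, 0.398 of the partner charge is not in target, and 88.0% of the starting material remains unturned.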